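**Plan**

- Retrosynthesis: the three O–benzyl bonds are cut first. C7–O is then traced to C7–Si, and C7–Si together with C8–H to the C7=C8 bond of a (Z)-2-aryloxycinnamyl diphenylsilyl ether. C7=C8 is cut by Horner–Wadsworth–Emmons logic into the ring A aldehyde and a ring B α-aryloxy phosphonoacetate. The C8–O4' bond comes from a carbenoid O–H insertion and the O4–glyceryl bond of ring A from a Mitsunobu etherification.
- Forward: ring B phenol → α-aryloxy phosphonate → union with the ring A aldehyde at C7=C8 → ester reduction and silylation of O9. The only ring formed is a 1,2-oxasilolane (Si–C7–C8–C9–O9), closed by hydrosilylation and opened again by oxidation; debenzylation ends the route.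
- Enabling feature: C7 (OH, H, ring A) and C8 (O4', H, C9) are neighbouring sp3 carbons. Oxygen (as silicon) and hydrogen can therefore be added syn across a flat C7=C8 enol ether, with O9, three atoms from C7, as the anchor for silicon.
- Stereochemistry: the erythro relationship comes from syn addition to the Z alkene, the absolute configuration from the chiral diphosphine on rhodium, and the C–Si oxidation retains configuration. The target is (7R,8S).

Key step: step 9

Assumption: which BINAP enantiomer directs silicon to the C7 face that leads to the (3R,4S)-oxasilolane cannot be predicted safely for this 2-aryloxy substrate; the enantiomer that furnishes 14 in a first small-scale run is the one used.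

**Route**

Step 1
Reactants: 1 4-allyl-2,6-dimethoxyphenol
Product: 3 3-(4-hydroxy-3,5-dimethoxyphenyl)propan-1-ol, via bis(9-BBN) adduct 2 (not isolated)
Conditions: 9-BBN (2.2 equiv), THF, 0 °C → rt; then 3 M NaOH, 30% H2O2, 0 °C → rt
Reagents that add atoms: hydrogen peroxide, OO
Why: Hydroboration–oxidation: the bulky 9-BBN adds anti-Markovnikov to the terminal alkene and alkaline peroxide turns C–B into the primary alcohol, while the phenol only consumes a second equivalent of borane as an aryl borinate that is hydrolysed in the work-up.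

Step 2
Reactants: 3 3-(4-hydroxy-3,5-dimethoxyphenyl)propan-1-ol
Product: 4 4-[3-(benzyloxy)propyl]-2,6-dimethoxyphenol
Conditions: NaH (2.2 equiv), DMF, 0 °C; BnBr (1.0 equiv), 0 °C → rt; 1 M HCl work-up
Reagents that add atoms: benzyl bromide, BrCc1ccccc1
Why: Williamson ether synthesis under dianion control: in the phenoxide–alkoxide dianion the alkoxide is far more basic and nucleophilic, and the phenoxide is flanked by two methoxy groups, so one equivalent of benzyl bromide should alkylate the side-chain oxygen only.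

Step 3
Reactants: 5 triethyl phosphonoacetate
Product: 6 triethyl diazophosphonoacetate (ethyl 2-diazo-2-(diethoxyphosphoryl)acetate)
Conditions: NaH, THF, 0 °C; then 4-acetamidobenzenesulfonyl azide, 0 °C → rt
Reagents that add atoms: 4-acetamidobenzenesulfonyl azide, CC(=O)Nc1ccc(cc1)S(=O)(=O)N=[N+]=[N-]
Why: Regitz diazo transfer: the sodium enolate of the phosphonoacetate attacks the terminal nitrogen of the sulfonyl azide and the adduct collapses to the diazo compound and the sulfonamide anion.

Step 4
Reactants: 4 4-[3-(benzyloxy)propyl]-2,6-dimethoxyphenol; 6 triethyl diazophosphonoacetate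
Product: 7 ethyl 2-{4-[3-(benzyloxy)propyl]-2,6-dimethoxyphenoxy}-2-(diethoxyphosphoryl)acetate (racemic)
Conditions: Rh2(OAc)4 (2 mol%), toluene, 80 °C, slow addition of 6
Reagents that add atoms: none
Why: Rhodium carbenoid O–H insertion: dirhodium tetraacetate, a dimer of divalent rhodium, converts the diazo compound into an electrophilic carbenoid that the phenol oxygen traps faster than the arene or the benzyl ether can, and a proton shift gives the α-aryloxy phosphonoacetate that carries the C8–O4' bond.

Step 5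
Reactants: 8 vanillin; 9 1,3-bis(benzyloxy)propan-2-ol
Product: 10 4-{[1,3-bis(benzyloxy)propan-2-yl]oxy}-3-methoxybenzaldehyde
Conditions: PPh3, DIAD, THF, 0 °C → rt
Reagents that add atoms: none
Why: Mitsunobu etherification: the acidic phenol of vanillin displaces the alkoxyphosphonium ion of the secondary alcohol, whose carbinol carbon is not stereogenic, so the inversion has no consequence.

Step 6
Reactants: 7 ethyl 2-{4-[3-(benzyloxy)propyl]-2,6-dimethoxyphenoxy}-2-(diethoxyphosphoryl)acetate; 10 4-{[1,3-bis(benzyloxy)propan-2-yl]oxy}-3-methoxybenzaldehyde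
Product: 11 ethyl (2Z)-2-{4-[3-(benzyloxy)propyl]-2,6-dimethoxyphenoxy}-3-(4-{[1,3-bis(benzyloxy)propan-2-yl]oxy}-3-methoxyphenyl)prop-2-enoate
Conditions: NaH, THF, 0 °C → rt
Reagents that add atoms: none
Why: Horner–Wadsworth–Emmons olefination: the stabilised α-aryloxy phosphonate anion adds reversibly to the aromatic aldehyde and the pathway that places ring A trans to the ester should dominate, so the (Z)-enol ether (ring A cis to O4') is expected as the major and more stable isomer and is freed from the (E)-isomer by chromatography.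

Step 7
Reactants: 11 ethyl (2Z)-2-aryloxycinnamate as named in step 6
Product: 12 (2Z)-2-{4-[3-(benzyloxy)propyl]-2,6-dimethoxyphenoxy}-3-(4-{[1,3-bis(benzyloxy)propan-2-yl]oxy}-3-methoxyphenyl)prop-2-en-1-ol
Conditions: i-Bu2AlH (DIBAL-H, 2.5 equiv), CH2Cl2, −78 °C; aq. KNaC4H4O6 (potassium sodium tartrate)
Reagents that add atoms: none
Why: Ester reduction with i-Bu2AlH: two hydride equivalents reduce the conjugated ester 1,2 to the allylic alcohol at low temperature without touching the enol ether, the benzyl ethers or the alkene geometry.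

Step 8
Reactants: 12 (2Z)-allylic alcohol as named in step 7
Product: 13 {[(2Z)-2-{4-[3-(benzyloxy)propyl]-2,6-dimethoxyphenoxy}-3-(4-{[1,3-bis(benzyloxy)propan-2-yl]oxy}-3-methoxyphenyl)prop-2-en-1-yl]oxy}diphenylsilane
Conditions: Ph2SiHCl, Et3N, DMAP (cat.), toluene, 0 °C → rt, argon; filtered under argon, volatiles removed, used at once
Reagents that add atoms: chlorodiphenylsilane, Cl[SiH](c1ccccc1)c1ccccc1
Why: Silyl ether formation: the primary allylic alcohol displaces chloride from the chlorosilane under amine base, which leaves the Si–H bond intact and places it on O9, three atoms from C7.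

Step 9
Reactants: 13 (Z)-allylic diphenylsilyl ether as named in step 8
Product: 14 (3R,4S)-4-{4-[3-(benzyloxy)propyl]-2,6-dimethoxyphenoxy}-3-(4-{[1,3-bis(benzyloxy)propan-2-yl]oxy}-3-methoxyphenyl)-2,2-diphenyl-1,2-oxasilolane (trans)
Conditions: [Rh(BINAP)(acetone)2]ClO4 (3 mol%, the enantiomer that gives the (3R,4S)-oxasilolane; from [Rh(BINAP)(nbd)]ClO4 and H2 in acetone), acetone, 25 °C, argon
Reagents that add atoms: none
Why: Proposed new method: oxidative addition of the Si–H bond of 13 to the cationic monovalent rhodium centre should give a trivalent rhodium silyl hydride, the tethered C7=C8 bond then inserts syn, and reductive elimination leaves silicon on C7 and hydrogen on C8 on the same face. The closest known reaction type is the rhodium–diphosphine-catalysed enantioselective intramolecular hydrosilylation of cinnamyl-type diarylsilyl ethers, which also makes a benzylic C–Si bond in a five-membered ring; it has not been shown for a trisubstituted alkene that carries an aryloxy group. The 1,2-oxasilolane closes in the 5-endo-trig mode, since the three-atom C9–O9–Si tether reaches C7 easily while bonding to C8 would need a four-membered ring, and C7 is also the carbon at which an enol ether normally accepts silicon. C7 is controlled by the alkene face that the BINAP–rhodium fragment selects; C8 follows from the syn delivery to the Z alkene, in which ring A and O4' are cis, so that the trans (3R,4S) ring and hence the erythro pattern results. The step needs enantiofacial selectivity (ligand), regioselectivity (tether) and an unchanged Z geometry before insertion (geometrically pure 13, room temperature); loss of the aryloxide by β-elimination is disfavoured because the medium is neutral, offers no nucleophile for silicon, and the ring holds the Si–C7–C8–O4' torsion short of 180°.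

Step 10
Reactants: 14 (3R,4S)-oxasilolane as named in step 9
Product: 15 (1R,2S)-2-{4-[3-(benzyloxy)propyl]-2,6-dimethoxyphenoxy}-1-(4-{[1,3-bis(benzyloxy)propan-2-yl]oxy}-3-methoxyphenyl)propane-1,3-diol
Conditions: 30% H2O2, KF, KHCO3, THF/MeOH (1:1), rt → 40 °C
Reagents that add atoms: hydrogen peroxide, OO
Why: Tamao–Fleming oxidation: hydroperoxide and fluoride add to the alkoxysilane, C7 migrates from silicon to oxygen with retention of configuration and hydrolysis of the Si–O bonds frees O7 and O9, while bicarbonate buffering and the known survival of β-alkoxy oxasilolanes under these conditions suggest that migration should outrun β-elimination of the C8 aryloxide.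

Step 11
Reactants: 15 (1R,2S)-tribenzyl diol as named in step 10
Product: 16 (1R,2S)-1-{4-[(1,3-dihydroxypropan-2-yl)oxy]-3-methoxyphenyl}-2-[4-(3-hydroxypropyl)-2,6-dimethoxyphenoxy]propane-1,3-diol (CNP0324330.3)
Conditions: H2 (1 atm), 10% Pd/C, EtOAc/EtOH, rt
Reagents that add atoms: none
Why: Catalytic hydrogenolysis: the three benzyl ethers are cleaved over palladium on carbon under neutral conditions, under which the benzylic C7–OH and the C8–O4' aryl ether react much more slowly and no stereocentre is touched.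

**Compound list**

1 | 4-allyl-2,6-dimethoxyphenol | COc1cc(CC=C)cc(OC)c1O | starting material
2 | 9-{3-[4-(9-borabicyclo[3.3.1]nonan-9-yloxy)-3,5-dimethoxyphenyl]propyl}-9-borabicyclo[3.3.1]nonane | COc1cc(CCCB2C3CCCC2CCC3)cc(OC)c1OB1C2CCCC1CCC2 | intermediate
3 | 3-(4-hydroxy-3,5-dimethoxyphenyl)propan-1-ol | COc1cc(CCCO)cc(OC)c1O | intermediate
4 | 4-[3-(benzyloxy)propyl]-2,6-dimethoxyphenol | COc1cc(CCCOCc2ccccc2)cc(OC)c1O | intermediate
5 | triethyl phosphonoacetate | CCOC(=O)CP(=O)(OCC)OCC | starting material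
6 | triethyl diazophosphonoacetate | CCOC(=O)C(=[N+]=[N-])P(=O)(OCC)OCC | intermediate
7 | ethyl 2-{4-[3-(benzyloxy)propyl]-2,6-dimethoxyphenoxy}-2-(diethoxyphosphoryl)acetate (racemic) | CCOC(=O)C(Oc1c(OC)cc(CCCOCc2ccccc2)cc1OC)P(=O)(OCC)OCC | intermediate
8 | vanillin | COc1cc(C=O)ccc1O | starting material
9 | 1,3-bis(benzyloxy)propan-2-ol | OC(COCc1ccccc1)COCc1ccccc1 | starting material
10 | 4-{[1,3-bis(benzyloxy)propan-2-yl]oxy}-3-methoxybenzaldehyde | COc1cc(C=O)ccc1OC(COCc1ccccc1)COCc1ccccc1 | intermediate
11 | ethyl (2Z)-2-{4-[3-(benzyloxy)propyl]-2,6-dimethoxyphenoxy}-3-(4-{[1,3-bis(benzyloxy)propan-2-yl]oxy}-3-methoxyphenyl)prop-2-enoate | COc1cc(/C=C(/C(=O)OCC)Oc2c(OC)cc(CCCOCc3ccccc3)cc2OC)ccc1OC(COCc1ccccc1)COCc1ccccc1 | intermediate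
12 | (2Z)-2-{4-[3-(benzyloxy)propyl]-2,6-dimethoxyphenoxy}-3-(4-{[1,3-bis(benzyloxy)propan-2-yl]oxy}-3-methoxyphenyl)prop-2-en-1-ol | COc1cc(/C=C(/CO)Oc2c(OC)cc(CCCOCc3ccccc3)cc2OC)ccc1OC(COCc1ccccc1)COCc1ccccc1 | intermediate
13 | {[(2Z)-2-{4-[3-(benzyloxy)propyl]-2,6-dimethoxyphenoxy}-3-(4-{[1,3-bis(benzyloxy)propan-2-yl]oxy}-3-methoxyphenyl)prop-2-en-1-yl]oxy}diphenylsilane | COc1cc(/C=C(/CO[SiH](c2ccccc2)c2ccccc2)Oc2c(OC)cc(CCCOCc3ccccc3)cc2OC)ccc1OC(COCc1ccccc1)COCc1ccccc1 | intermediate
14 | (3R,4S)-4-{4-[3-(benzyloxy)propyl]-2,6-dimethoxyphenoxy}-3-(4-{[1,3-bis(benzyloxy)propan-2-yl]oxy}-3-methoxyphenyl)-2,2-diphenyl-1,2-oxasilolane (trans) | COc1cc([C@H]3[Si](c4ccccc4)(c4ccccc4)OC[C@@H]3Oc2c(OC)cc(CCCOCc4ccccc4)cc2OC)ccc1OC(COCc1ccccc1)COCc1ccccc1 | intermediate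
15 | (1R,2S)-2-{4-[3-(benzyloxy)propyl]-2,6-dimethoxyphenoxy}-1-(4-{[1,3-bis(benzyloxy)propan-2-yl]oxy}-3-methoxyphenyl)propane-1,3-diol | COc1cc([C@@H](O)[C@H](CO)Oc2c(OC)cc(CCCOCc3ccccc3)cc2OC)ccc1OC(COCc1ccccc1)COCc1ccccc1 | intermediate
16 | (1R,2S)-1-{4-[(1,3-dihydroxypropan-2-yl)oxy]-3-methoxyphenyl}-2-[4-(3-hydroxypropyl)-2,6-dimethoxyphenoxy]propane-1,3-diol | COc1cc([C@@H](O)[C@H](CO)Oc2c(OC)cc(CCCO)cc2OC)ccc1OC(CO)CO | target

**Step count and risks**

Total steps: 11. Longest linear sequence: 9 steps (steps 1, 2, 4, 6, 7, 8, 9, 10, 11) from 4-allyl-2,6-dimethoxyphenol.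

Steps most likely to fail:

1. Step 9. The trisubstituted, electron-rich and heavily oxygenated enol ether may fail to insert, the allylic silyl ether may isomerise or redistribute at silicon on the metal, or facial selectivity may be insufficient. The fallback uses known chemistry only, sets out from 4 and 10 and returns at 15.
 - Phenol 4 would be alkylated with bromoacetic acid (NaH, THF) to {4-[3-(benzyloxy)propyl]-2,6-dimethoxyphenoxy}acetic acid F1.
 - F1 would be activated with pivaloyl chloride and Et3N as the mixed pivalic anhydride F2 and acylated in the same flask with lithiated (R)-4-benzyl-1,3-oxazolidin-2-one (n-BuLi, THF, −78 °C) to the (4R)-N-aryloxyacetyl oxazolidinone F3.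
 - The dibutylboron enolate of F3 (Bu2BOTf, i-Pr2NEt, CH2Cl2, −78 °C) would add to aldehyde 10 in an Evans syn-aldol reaction to give the (2R,3S)-aldol adduct F4. This has C8 as in the target and C7 epimeric (threo pattern).
 - Mitsunobu inversion of the benzylic hydroxyl with 4-nitrobenzoic acid (PPh3, DIAD, THF) would give the (2R,3R)-4-nitrobenzoate F5.
 - LiBH4 in THF–MeOH would remove the auxiliary reductively and cleave the ester to deliver 15.

2. Step 10. Once silicon is activated by fluoride and hydroperoxide, the C8 aryloxide may be lost by β-elimination, or a phenyl group may leave silicon in place of C7, or the hindered diarylsilane may oxidise too slowly. The fallback changes the tether, sets out from 12 and returns at 15.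
 - Alcohol 12 would be silylated with 1,1,3,3-tetramethyldisilazane to the (Z)-allylic dimethylsilyl ether F6.
 - F6 would be cyclised with the catalyst of step 9 (BINAP of the required handedness) to the (3R,4S)-2,2-dimethyl-1,2-oxasilolane F7.
 - This alkoxydialkylsilane would be oxidised without fluoride (30% H2O2, KHCO3, THF/MeOH, rt), so that no fluorosilicate forms and no aryl group on silicon competes, to give 15.
 - The enantioselectivity with the smaller silyl group would have to be re-established.

3. Step 6. Poor Z/E selectivity in the olefination, or inseparable geometric isomers, would pass on as threo contamination after the syn addition. The fallback replaces the olefination by aldol addition and elimination, sets out from 4 and 10 and returns at 11.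
 - Phenol 4 would be alkylated with ethyl bromoacetate (K2CO3, acetone) to ethyl {4-[3-(benzyloxy)propyl]-2,6-dimethoxyphenoxy}acetate F8.
 - Its lithium enolate (LiN(i-Pr)2, THF, −78 °C) would add to aldehyde 10 to give ethyl 2-aryloxy-3-aryl-3-hydroxypropanoate F9 as a mixture of diastereomers that needs no separation.
 - Mesylation (MsCl, Et3N, CH2Cl2, 0 °C) would give the 3-methanesulfonyloxy ester F10, and E1cB elimination with DBU in the same flask should converge on the more stable (Z)-ester 11.

Further compounds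

F1 | step 9 | {4-[3-(benzyloxy)propyl]-2,6-dimethoxyphenoxy}acetic acid | COc1cc(CCCOCc2ccccc2)cc(OC)c1OCC(=O)O
F2 | step 9 | {4-[3-(benzyloxy)propyl]-2,6-dimethoxyphenoxy}acetic 2,2-dimethylpropanoic anhydride | COc1cc(CCCOCc2ccccc2)cc(OC)c1OCC(=O)OC(=O)C(C)(C)C
F3 | step 9 | (4R)-4-benzyl-3-({4-[3-(benzyloxy)propyl]-2,6-dimethoxyphenoxy}acetyl)-1,3-oxazolidin-2-one | COc1cc(CCCOCc2ccccc2)cc(OC)c1OCC(=O)N1[C@H](Cc2ccccc2)COC1=O
F4 | step 9 | (4R)-4-benzyl-3-[(2R,3S)-2-{4-[3-(benzyloxy)propyl]-2,6-dimethoxyphenoxy}-3-(4-{[1,3-bis(benzyloxy)propan-2-yl]oxy}-3-methoxyphenyl)-3-hydroxypropanoyl]-1,3-oxazolidin-2-one | O=C([C@H](Oc1c(OC)cc(CCCOCc2ccccc2)cc1OC)[C@@H](O)c1ccc(OC(COCc2ccccc2)COCc2ccccc2)c(OC)c1)N1[C@H](Cc2ccccc2)COC1=O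
F5 | step 9 | (4R)-4-benzyl-3-[(2R,3R)-2-{4-[3-(benzyloxy)propyl]-2,6-dimethoxyphenoxy}-3-(4-{[1,3-bis(benzyloxy)propan-2-yl]oxy}-3-methoxyphenyl)-3-(4-nitrobenzoyloxy)propanoyl]-1,3-oxazolidin-2-one | O=C([C@H](Oc1c(OC)cc(CCCOCc2ccccc2)cc1OC)[C@H](OC(=O)c1ccc(cc1)[N+](=O)[O-])c1ccc(OC(COCc2ccccc2)COCc2ccccc2)c(OC)c1)N1[C@H](Cc2ccccc2)COC1=O
F6 | step 10 | {[(2Z)-2-{4-[3-(benzyloxy)propyl]-2,6-dimethoxyphenoxy}-3-(4-{[1,3-bis(benzyloxy)propan-2-yl]oxy}-3-methoxyphenyl)prop-2-en-1-yl]oxy}dimethylsilane | COc1cc(/C=C(/CO[SiH](C)C)Oc2c(OC)cc(CCCOCc3ccccc3)cc2OC)ccc1OC(COCc1ccccc1)COCc1ccccc1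
F7 | step 10 | (3R,4S)-4-{4-[3-(benzyloxy)propyl]-2,6-dimethoxyphenoxy}-3-(4-{[1,3-bis(benzyloxy)propan-2-yl]oxy}-3-methoxyphenyl)-2,2-dimethyl-1,2-oxasilolane | COc1cc([C@H]3[Si](C)(C)OC[C@@H]3Oc2c(OC)cc(CCCOCc4ccccc4)cc2OC)ccc1OC(COCc1ccccc1)COCc1ccccc1
F8 | step 6 | ethyl {4-[3-(benzyloxy)propyl]-2,6-dimethoxyphenoxy}acetate | CCOC(=O)COc1c(OC)cc(CCCOCc2ccccc2)cc1OC
F9 | step 6 | ethyl 2-{4-[3-(benzyloxy)propyl]-2,6-dimethoxyphenoxy}-3-(4-{[1,3-bis(benzyloxy)propan-2-yl]oxy}-3-methoxyphenyl)-3-hydroxypropanoate (mixture of diastereomers) | CCOC(=O)C(Oc1c(OC)cc(CCCOCc2ccccc2)cc1OC)C(O)c1ccc(OC(COCc2ccccc2)COCc2ccccc2)c(OC)c1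
F10 | step 6 | ethyl 2-{4-[3-(benzyloxy)propyl]-2,6-dimethoxyphenoxy}-3-(4-{[1,3-bis(benzyloxy)propan-2-yl]oxy}-3-methoxyphenyl)-3-(methanesulfonyloxy)propanoate (mixture of diastereomers) | CCOC(=O)C(Oc1c(OC)cc(CCCOCc2ccccc2)cc1OC)C(OS(C)(=O)=O)c1ccc(OC(COCc2ccccc2)COCc2ccccc2)c(OC)c1
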